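**Retrosynthetic overview**

1. Manumycin G ⇒ Stille union, inside the lower triene, of a core vinylstannane that already carries the upper trienamide with a bromodienamide of 2-amino-3-hydroxycyclopent-2-enone. The five-membered ring is carried in from cyclopentane-1,3-dione and is never built.
2. Core amide ⇒ 2-azido-epoxyquinol vinylstannane + (2E,4E,6E)-8-methylnona-2,4,6-trienoic acid (Staudinger/aza-Wittig amidation).
3. Azido-enone ⇒ meso all-cis bis-epoxy quinol. One of its two enantiotopic oxiranes is opened by azide under chiral chromium catalysis and eliminated, which brings in N, the C2=C3 bond and the absolute configuration.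
4. Bis-epoxy quinol ⇒ 1,4-benzoquinone + (E)-2-stannylvinyllithium + t-BuOOH in one flask. The six-membered ring comes from the quinone; the two oxiranes, the only rings made in the route, close together in the first step, and one is later spent.

Assumption: ring atoms are numbered C1 (C=O), C2 (N), C3, C4 (C–OH), C5, C6 (oxirane carbons); the target is then 4S,5R,6S with OH cis to the oxirane oxygen. While tin sits on the side chain the C4 descriptor reads R (Sn outranks N in the CIP walk), although nothing moves in space.

**Step 1**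
Reactants: 1 (E)-1,2-bis(tributylstannyl)ethene; 2 1,4-benzoquinone
Product: 6 meso-(2R,3S,5R,6S)-2,3:5,6-diepoxy-4-hydroxy-4-[(E)-2-(tributylstannyl)ethenyl]cyclohexan-1-one (both oxirane O cis to OH), via stannylvinyllithium 3 (not isolated), via lithium quinolate 4 (not isolated), via mono-epoxide 5 (not isolated)
Conditions: 1, n-BuLi (1.0 equiv), THF, −78 °C, 1 h; cannulate into 2 (1.0 equiv), THF, −78 °C; then anhydrous t-BuOOH in decane (3 equiv), −78 → 0 °C; H2O quench
Reagents that add atoms: tert-butyl hydroperoxide, CC(C)(C)OO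
Why: Tin–lithium exchange gives 3, which adds 1,2 to one carbonyl of the quinone (organolithium quinol synthesis), and the lithium alkoxide 4 then converts t-BuOOH into LiOOt-Bu and guides it twice onto its own face of the dienone (hydroxyl-directed Weitz–Scheffer epoxidation), so both oxiranes close in the same flask cis to the OH group and the product is an achiral meso compound in which the relative configuration of C4, C5 and C6 of the target is already in place.

**Step 2**
Reactants: 6 meso bis-epoxy quinol
Product: 8 (4R,5R,6S)-2-azido-5,6-epoxy-4-hydroxy-4-[(E)-2-(tributylstannyl)ethenyl]cyclohex-2-en-1-one, via azido silyl ether 7 (not isolated)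
Conditions: (S,S)-(salen)CrCl (C36H52ClCrN2O2, the trivalent chromium chloride complex of N,N′-bis(3,5-di-tert-butylsalicylidene)cyclohexane-1,2-diamine, 5 mol %), Me3SiN3 (1.05 equiv), t-BuOMe, −10 °C → rt; then 1,8-diazabicyclo[5.4.0]undec-7-ene (DBU, 1.1 equiv), CH2Cl2, −40 → 0 °C
Reagents that add atoms: azidotrimethylsilane, C[Si](C)(C)N=[N+]=[N-]
Why: Proposed new method: catalytic enantioselective desymmetrisation of a meso bis(α,β-epoxy ketone), reasoned from the Jacobsen azidolysis of meso epoxides with Me3SiN3 (closest known reaction, also known on a meso epoxy ketone followed by β-elimination), in which one chromium centre binds an oxirane as a Lewis acid and a second delivers azide by SN2 with inversion to the carbonyl-activated α-carbon (C3 is neopentylic and shielded), the chiral complex choosing the R-configured α-carbon C2 of one of the two enantiotopic oxiranes, after which E1cB loss of trimethylsilanolate from 7 erases C2 and C3 and leaves C4, C5 and C6 of the untouched half as a single enantiomer with the oxirane still cis to OH; the sense of induction (S,S complex proposed by spatial analogy with cyclohexene oxide) is to be confirmed on the first run, the R,R complex giving the mirror image.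

**Step 3**
Reactants: 9 (E)-4-methylpent-2-enal; 10 triethyl 4-phosphonocrotonate
Product: 12 (2E,4E,6E)-8-methylnona-2,4,6-trienoic acid, via ethyl trienoate 11 (not isolated)
Conditions: LiOH·H2O, 4 Å molecular sieves, THF, reflux; then LiOH, MeOH/H2O, rt; aq. HCl to pH 2
Reagents that add atoms: lithium hydroxide, [Li+].[OH-]
Why: Vinylogous Horner–Wadsworth–Emmons olefination of the stabilised phosphonate gives the new 4E double bond under thermodynamic control while the 2E and 6E bonds are carried in from 10 and 9, and the ester is saponified by added LiOH in the same flask; no stereocentre is involved.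

**Step 4**
Reactants: 8 azido-enone; 12 trienoic acid
Product: 16 (2E,4E,6E)-N-{(4R,5R,6S)-5,6-epoxy-4-hydroxy-1-oxo-4-[(E)-2-(tributylstannyl)ethenyl]cyclohex-2-en-2-yl}-8-methylnona-2,4,6-trienamide, via iminophosphorane 13 (not isolated), via trienoyl chloride 14 (not isolated), via imidoyl chloride 15 (not isolated)
Conditions: 8, PMe3 (1.0 equiv), THF, −20 → 0 °C; 12, 1-chloro-N,N,2-trimethylprop-1-en-1-amine, CH2Cl2, 0 °C (second flask); combine at −20 → 0 °C; then aq. NaHCO3/THF, rt
Reagents that add atoms: water, O
Why: Staudinger reaction of the vinyl azide gives iminophosphorane 13, whose aza-Wittig reaction with acid chloride 14 gives imidoyl chloride 15 that hydrolyses to the enamide on bicarbonate work-up, so the self-condensing free 2-aminoenone is never set free, the hindered tertiary alcohol and the vinylstannane are left alone, and no stereocentre is touched.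

**Step 5**
Reactants: 17 potassium (1E,3E)-5-oxopenta-1,3-dien-1-olate (glutaconaldehyde potassium salt)
Product: 18 (2E,4E)-5-bromopenta-2,4-dienal
Conditions: PPh3, Br2, CH2Cl2, 0 °C; then 17, 0 °C → rt
Reagents that add atoms: bromine, BrBr
Why: Dibromotriphenylphosphorane turns the enolate oxygen of the vinylogous carboxylate into an oxyphosphonium leaving group that bromide displaces by addition–elimination (vinylogous acid bromide formation, the same logic as an Appel reaction), and the conjugated 2E,4E isomer is the thermodynamic product.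

**Step 6**
Reactants: 18 (2E,4E)-5-bromopenta-2,4-dienal
Product: 19 (2E,4E)-5-bromopenta-2,4-dienoic acid
Conditions: NaClO2, NaH2PO4, 2-methylbut-2-ene, t-BuOH/H2O, 0 °C → rt
Reagents that add atoms: sodium chlorite, [Na+].[O-]Cl=O
Why: Pinnick oxidation converts the enal chemoselectively into the acid, 2-methylbut-2-ene trapping the HOCl that would otherwise add to the bromodiene, and both double bond geometries are retained.

**Step 7**
Reactants: 20 cyclopentane-1,3-dione
Product: 21 2-(hydroxyimino)cyclopentane-1,3-dione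
Conditions: NaNO2, aq. HCl, 0 °C
Reagents that add atoms: sodium nitrite, [Na+].[O-]N=O
Why: Electrophilic nitrosation of the enol of the 1,3-dione at C2 by nitrous acid and tautomerisation give the 2-oxime (the first half of a Knorr-type amination).

**Step 8**
Reactants: 21 2-(hydroxyimino)cyclopentane-1,3-dione
Product: 22 2-amino-3-hydroxycyclopent-2-en-1-one hydrochloride
Conditions: H2 (1 atm), Pd/C (10 %), HCl, MeOH, rt
Reagents that add atoms: hydrogen chloride, Cl
Why: Catalytic hydrogenation cleaves the N–O bond and reduces the C=N bond of the oxime, and protonation by HCl traps the aminoenol as its stable hydrochloride, the vinylogous acid itself being inert to hydrogen under these conditions.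

**Step 9**
Reactants: 19 (2E,4E)-5-bromopenta-2,4-dienoic acid; 22 2-amino-3-hydroxycyclopent-2-en-1-one hydrochloride
Product: 24 (2E,4E)-5-bromo-N-(2-hydroxy-5-oxocyclopent-1-en-1-yl)penta-2,4-dienamide, via bromodienoyl chloride 23 (not isolated)
Conditions: 19, 1-chloro-N,N,2-trimethylprop-1-en-1-amine, CH2Cl2, 0 °C; then 22, NaHCO3, THF/H2O, 0 °C → rt
Reagents that add atoms: none
Why: Neutral chloroenamine activation gives acid chloride 23 without hydrogen halide addition to the diene, and Schotten–Baumann acylation then takes place at nitrogen of the liberated amine (any enol ester formed is hydrolysed or transfers to N in the bicarbonate medium), with the 2E,4E geometry unchanged.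

**Step 10**
Reactants: 16 core vinylstannane amide; 24 bromodienamide
Product: 25 manumycin G
Conditions: PdCl2(MeCN)2 (5 mol %), DMF, rt, dark
Reagents that add atoms: none
Why: Stille coupling (the divalent palladium salt is reduced in the flask to zerovalent palladium, which inserts into the dienyl C–Br bond, transmetalates with the vinylstannane and eliminates reductively) joins the two sp2 carbons with retention of both double bond geometries under neutral conditions that spare the epoxide, the tertiary alcohol, the enol and all three stereocentres.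

**Compound list**

1 | (E)-1,2-bis(tributylstannyl)ethene | CCCC[Sn](CCCC)(CCCC)/C=C/[Sn](CCCC)(CCCC)CCCC | starting material
2 | 1,4-benzoquinone | O=C1C=CC(=O)C=C1 | starting material
3 | (E)-2-(tributylstannyl)ethenyllithium | [Li]/C=C/[Sn](CCCC)(CCCC)CCCC | intermediate
4 | lithium 4-oxo-1-[(E)-2-(tributylstannyl)ethenyl]cyclohexa-2,5-dien-1-olate | [Li+].[O-]C1(/C=C/[Sn](CCCC)(CCCC)CCCC)C=CC(=O)C=C1 | intermediate
5 | rac-(4R*,5R*,6S*)-5,6-epoxy-4-hydroxy-4-[(E)-2-(tributylstannyl)ethenyl]cyclohex-2-en-1-one (OH cis to oxirane O; one enantiomer drawn) | O=C1C=C[C@@](O)(/C=C/[Sn](CCCC)(CCCC)CCCC)[C@@H]2O[C@@H]21 | intermediate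
6 | meso-(2R,3S,5R,6S)-2,3:5,6-diepoxy-4-hydroxy-4-[(E)-2-(tributylstannyl)ethenyl]cyclohexan-1-one (both oxirane O cis to OH) | O=C1[C@@H]2O[C@@H]2[C@@](O)(/C=C/[Sn](CCCC)(CCCC)CCCC)[C@@H]2O[C@@H]21 | intermediate
7 | (2S,3S,4R,5R,6S)-2-azido-5,6-epoxy-4-hydroxy-4-[(E)-2-(tributylstannyl)ethenyl]-3-(trimethylsilyloxy)cyclohexan-1-one (azide trans to the silyloxy group; silyloxy, OH and oxirane O on one face) | O=C1[C@@H](N=[N+]=[N-])[C@H](O[Si](C)(C)C)[C@@](O)(/C=C/[Sn](CCCC)(CCCC)CCCC)[C@@H]2O[C@@H]21 | intermediate
8 | (4R,5R,6S)-2-azido-5,6-epoxy-4-hydroxy-4-[(E)-2-(tributylstannyl)ethenyl]cyclohex-2-en-1-one (OH cis to oxirane O) | O=C1C(N=[N+]=[N-])=C[C@@](O)(/C=C/[Sn](CCCC)(CCCC)CCCC)[C@@H]2O[C@@H]21 | intermediate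
9 | (E)-4-methylpent-2-enal | CC(C)/C=C/C=O | starting material
10 | triethyl 4-phosphonocrotonate (ethyl (E)-4-(diethoxyphosphoryl)but-2-enoate) | CCOC(=O)/C=C/CP(=O)(OCC)OCC | starting material
11 | ethyl (2E,4E,6E)-8-methylnona-2,4,6-trienoate | CCOC(=O)/C=C/C=C/C=C/C(C)C | intermediate
12 | (2E,4E,6E)-8-methylnona-2,4,6-trienoic acid | CC(C)/C=C/C=C/C=C/C(=O)O | intermediate
13 | (4R,5R,6S)-5,6-epoxy-4-hydroxy-4-[(E)-2-(tributylstannyl)ethenyl]-2-[(trimethyl-λ5-phosphanylidene)amino]cyclohex-2-en-1-one | O=C1C(N=P(C)(C)C)=C[C@@](O)(/C=C/[Sn](CCCC)(CCCC)CCCC)[C@@H]2O[C@@H]21 | intermediate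
14 | (2E,4E,6E)-8-methylnona-2,4,6-trienoyl chloride | CC(C)/C=C/C=C/C=C/C(Cl)=O | intermediate
15 | (2E,4E,6E)-N-{(4R,5R,6S)-5,6-epoxy-4-hydroxy-1-oxo-4-[(E)-2-(tributylstannyl)ethenyl]cyclohex-2-en-2-yl}-8-methylnona-2,4,6-trienimidoyl chloride | CC(C)/C=C/C=C/C=C/C(Cl)=NC1=C[C@@](O)(/C=C/[Sn](CCCC)(CCCC)CCCC)[C@@H]2O[C@@H]2C1=O | intermediate
16 | (2E,4E,6E)-N-{(4R,5R,6S)-5,6-epoxy-4-hydroxy-1-oxo-4-[(E)-2-(tributylstannyl)ethenyl]cyclohex-2-en-2-yl}-8-methylnona-2,4,6-trienamide | CC(C)/C=C/C=C/C=C/C(=O)NC1=C[C@@](O)(/C=C/[Sn](CCCC)(CCCC)CCCC)[C@@H]2O[C@@H]2C1=O | intermediate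
17 | potassium (1E,3E)-5-oxopenta-1,3-dien-1-olate (glutaconaldehyde potassium salt) | [K+].[O-]/C=C/C=C/C=O | starting material
18 | (2E,4E)-5-bromopenta-2,4-dienal | O=C/C=C/C=C/Br | intermediate
19 | (2E,4E)-5-bromopenta-2,4-dienoic acid | OC(=O)/C=C/C=C/Br | intermediate
20 | cyclopentane-1,3-dione | O=C1CCC(=O)C1 | starting material
21 | 2-(hydroxyimino)cyclopentane-1,3-dione | ON=C1C(=O)CCC1=O | intermediate
22 | 2-amino-3-hydroxycyclopent-2-en-1-one hydrochloride | Cl.NC1=C(O)CCC1=O | intermediate
23 | (2E,4E)-5-bromopenta-2,4-dienoyl chloride | ClC(=O)/C=C/C=C/Br | intermediate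
24 | (2E,4E)-5-bromo-N-(2-hydroxy-5-oxocyclopent-1-en-1-yl)penta-2,4-dienamide | O=C(/C=C/C=C/Br)NC1=C(O)CCC1=O | intermediate
25 | manumycin G, (2E,4E,6E)-N-{(4S,5R,6S)-5,6-epoxy-4-hydroxy-4-[(1E,3E,5E)-7-[(2-hydroxy-5-oxocyclopent-1-en-1-yl)amino]-7-oxohepta-1,3,5-trien-1-yl]-1-oxocyclohex-2-en-2-yl}-8-methylnona-2,4,6-trienamide | CC(C)/C=C/C=C/C=C/C(=O)NC1=C[C@@](O)(/C=C/C=C/C=C/C(=O)NC2=C(O)CCC2=O)[C@@H]2O[C@@H]2C1=O | target

**Step count and risk**

Total: 10 steps. Longest linear sequence: 4 steps (1 → 2 → 4 → 10; the chains 5 → 6 → 9 → 10 and 7 → 8 → 9 → 10 are equally long).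

The three steps most likely to fail are steps 1, 2 and 4.

Step 1 may lose material to electron transfer from 3 to the quinone, or the peroxide stage may stall at 5 in the lithium/THF medium. The fallback sets out from 3 and comes back at 6. Compound 3 is added instead to purchased 4,4-dimethoxycyclohexa-2,5-dien-1-one (COC1(OC)C=CC(=O)C=C1), a masked quinone that cannot be reduced to the hydroquinone, and aqueous work-up gives the ketal carbinol 4,4-dimethoxy-1-[(E)-2-(tributylstannyl)ethenyl]cyclohexa-2,5-dien-1-ol F1. Brief treatment with pyridinium p-toluenesulfonate in wet acetone releases the free quinol 4-hydroxy-4-[(E)-2-(tributylstannyl)ethenyl]cyclohexa-2,5-dien-1-one F2. F2 is isolated and bis-epoxidised in a separate, aqueous hydroxyl-directed Weitz–Scheffer reaction (30 % H2O2, LiOH, THF/H2O, 0 °C) through 5 to 6.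

Step 2 may give low enantioselectivity or slow turnover, because the oxiranes are electron-poor and the substrate class is untested. The fallback sets out from 6 and comes back at 8, and replaces asymmetric catalysis by resolution. Compound 6 is opened with Me3SiN3 under racemic (salen)CrCl (C36H52ClCrN2O2), which gives 7 together with its mirror image, the (2R,3R,4S,5S,6R)-azido silyl ether F3. DBU then gives 8 together with the (4S,5S,6R)-azido enone F4. Preparative supercritical-fluid chromatography on a cellulose tris(3,5-dimethylphenylcarbamate) phase removes F4 and delivers enantiopure 8 at half the throughput.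

Step 4 may suffer from phosphine attack on the epoxy enone, acylation at carbon of the vinylogous iminophosphorane, or incomplete hydrolysis of 15. The fallback sets out from 8 (and from 14, made from 12 as before) and comes back at 16. Compound 14 is quenched with NaSH to give (2E,4E,6E)-8-methylnona-2,4,6-trienethioic S-acid F5. F5 is combined directly with azide 8 (2,6-lutidine, MeOH, rt): the thiocarboxylate adds to the electron-poor vinyl azide and the thiatriazoline collapses with loss of nitrogen and sulfur. This forms 16 without phosphorus reagents and without a free aminoenone.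

**Further compounds**

F1 | step 1 | 4,4-dimethoxy-1-[(E)-2-(tributylstannyl)ethenyl]cyclohexa-2,5-dien-1-ol | COC1(OC)C=CC(O)(/C=C/[Sn](CCCC)(CCCC)CCCC)C=C1
F2 | step 1 | 4-hydroxy-4-[(E)-2-(tributylstannyl)ethenyl]cyclohexa-2,5-dien-1-one | O=C1C=CC(O)(/C=C/[Sn](CCCC)(CCCC)CCCC)C=C1
F3 | step 2 | (2R,3R,4S,5S,6R)-2-azido-5,6-epoxy-4-hydroxy-4-[(E)-2-(tributylstannyl)ethenyl]-3-(trimethylsilyloxy)cyclohexan-1-one (mirror image of 7) | O=C1[C@H](N=[N+]=[N-])[C@@H](O[Si](C)(C)C)[C@](O)(/C=C/[Sn](CCCC)(CCCC)CCCC)[C@H]2O[C@H]21
F4 | step 2 | (4S,5S,6R)-2-azido-5,6-epoxy-4-hydroxy-4-[(E)-2-(tributylstannyl)ethenyl]cyclohex-2-en-1-one (mirror image of 8) | O=C1C(N=[N+]=[N-])=C[C@](O)(/C=C/[Sn](CCCC)(CCCC)CCCC)[C@H]2O[C@H]21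
F5 | step 4 | (2E,4E,6E)-8-methylnona-2,4,6-trienethioic S-acid | CC(C)/C=C/C=C/C=C/C(=O)S
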